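**Retrosynthetic overview**
1. Atom numbers follow ent-kaurane usage (C-1 ring A ketone, C-3/C-6 ether carbons, C-4 CMe2, C-7 lactone C=O, C-10 spiro carbon, C-15 ketone, C-16 carbinol, C-20 lactone CH2). Ring D is opened first: the C13–C16 bond and the tertiary alcohol come from an intramolecular carbonyl-ene reaction of a C-8 pyruvoyl group with a C12=C13 alkene. The ether ring comes from oxa-Michael addition of C6–OH to a ring A enone.
2. Ring C comes from a Diels–Alder reaction of buta-1,3-diene with the C8=C9 bond of an alkylidene β-keto-δ-lactone, which gives the cis lactone/ring C fusion.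
3. Ring A and the δ-lactone (ring B) come together from a cyclopentanol. An allyl α-diazo-β-keto ester is cyclopropanated intramolecularly; Lewis-acid scission of the C8–C10 cyclopropane bond with 1,2-shift of C-5 from C-1 to C-10 then turns the cyclopentanol into cyclohexanone ring A and the γ-lactone into the δ-lactone.
4. Enabling feature: spiro C-10 is α to the C-1 ketone of ring A and 1,3-related through C-9 to C-8, which carries two acyl groups (C-7 lactone carbonyl, C-15 ketone). This is the pattern of a ring-opened donor–acceptor cyclopropane whose donor carbon bore a tertiary carbinol.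
5. Order of ring formation: enantiopure cyclopentanone (Evans aldol, hydroacylation) → rings A + B (key step) → ring C → ether ring → ring D.

Key step: step 11

Assumption: C-8 of 20 and 21 is configurationally labile (β-keto lactone), so both are carried and drawn without a defined configuration there; it is erased in step 12. TBS = tert-butyldimethylsilyl, TMS = trimethylsilyl.

**Step 1**
Reactants: 1 3,3-dimethylpent-4-enoic acid; 2 (S)-4-benzyloxazolidin-2-one
Product: 4 (S)-4-benzyl-3-(3,3-dimethylpent-4-enoyl)oxazolidin-2-one, via mixed pivalic anhydride 3 (not isolated)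
Conditions: PivCl, Et3N, THF, −20 °C; then 2, LiCl, −20 °C → rt
Reagents that add atoms: none
Why: N-Acylation of the oxazolidinone by the mixed pivalic anhydride (acyl transfer at the less hindered carbonyl, LiCl-assisted) is the standard attachment of an Evans auxiliary and creates no stereocentre.

**Step 2**
Reactants: 4 (S)-4-benzyl-3-(3,3-dimethylpent-4-enoyl)oxazolidin-2-one
Product: 5 (S)-4-benzyl-3-[(R)-2-(hydroxymethyl)-3,3-dimethylpent-4-enoyl]oxazolidin-2-one
Conditions: TiCl4, i-Pr2NEt, CH2Cl2, 0 °C; then 1,3,5-trioxane, TiCl4, 0 °C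
Reagents that add atoms: 1,3,5-trioxane, C1OCOCO1
Why: Evans aldol-type hydroxymethylation in which the chelated Z-titanium enolate is attacked by TiCl4-activated formaldehyde (from trioxane) on the face away from the benzyl group, which sets the future C-5 as R.

**Step 3**
Reactants: 5 (S)-4-benzyl-3-[(R)-2-(hydroxymethyl)-3,3-dimethylpent-4-enoyl]oxazolidin-2-one
Product: 6 (S)-4-benzyl-3-[(R)-2-(TBSO-methyl)-3,3-dimethylpent-4-enoyl]oxazolidin-2-one
Conditions: TBSCl, imidazole, DMF, rt
Reagents that add atoms: tert-butyldimethylsilyl chloride, CC(C)(C)[Si](C)(C)Cl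
Why: Silyl ether formation masks the new primary alcohol and keeps the two CH2O arms at C-5 different before the auxiliary is removed, so the stereocentre is preserved.

**Step 4**
Reactants: 6 (S)-4-benzyl-3-[(R)-2-(TBSO-methyl)-3,3-dimethylpent-4-enoyl]oxazolidin-2-one
Product: 7 (S)-2-(TBSO-methyl)-3,3-dimethylpent-4-en-1-ol
Conditions: LiBH4, MeOH (1 equiv), THF, 0 °C
Reagents that add atoms: none
Why: Reductive cleavage of the N-acyl oxazolidinone with LiBH4 (hydride attack at the exocyclic carbonyl) should give the primary alcohol and the recoverable auxiliary without touching C-5 or the silyl ether.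

**Step 5**
Reactants: 7 (S)-2-(TBSO-methyl)-3,3-dimethylpent-4-en-1-ol
Product: 8 (R)-2-(TBSO-methyl)-3,3-dimethylpent-4-enal
Conditions: Dess–Martin periodinane, NaHCO3, CH2Cl2, 0 °C → rt
Reagents that add atoms: none
Why: Dess–Martin oxidation under bicarbonate buffer should give the α-branched aldehyde without epimerisation at C-5.

**Step 6**
Reactants: 8 (R)-2-(TBSO-methyl)-3,3-dimethylpent-4-enal
Product: 9 (R)-2-(TBSO-methyl)-3,3-dimethylcyclopentan-1-one
Conditions: [Rh(nbd)(dppe)]BF4 (5 mol %, activated with H2), CH2Cl2, rt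
Reagents that add atoms: none
Why: Intramolecular hydroacylation of a 4-pentenal with a cationic monovalent rhodium diphosphine catalyst (C–H oxidative addition, alkene insertion, reductive elimination) closes the cyclopentanone, helped by the gem-dimethyl group, and leaves C-5 untouched.

**Step 7**
Reactants: 9 (R)-2-(TBSO-methyl)-3,3-dimethylcyclopentan-1-one; 10 2-bromoprop-2-en-1-ol
Product: 13 2-[(1R,2R)-2-(TBSO-methyl)-3,3-dimethyl-1-(TMSO)cyclopentyl]prop-2-en-1-ol, via diol dialkoxide 11 (not isolated), via bis-silyl ether 12 (not isolated)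
Conditions: 10, t-BuLi (3 equiv), Et2O, −78 → 0 °C; CeCl3, THF, −78 °C; then 9; then TMSCl, −78 → 0 °C; then PPTS, MeOH, 0 °C
Reagents that add atoms: trimethylsilyl chloride, C[Si](C)(C)Cl
Why: 1,2-Addition of the alkenylcerium reagent (organocerium addition, which suppresses enolisation of the epimerisable ketone) should occur anti to the adjacent CH2OTBS group and so set C-1 as R, after which exhaustive silylation and selective acid methanolysis of the primary trimethylsilyl ether leave only the tertiary alcohol protected.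

**Step 8**
Reactants: 14 methyl 2,2-dimethoxypropanoate; 15 methyl acetate
Product: 16 methyl 4,4-dimethoxy-3-oxopentanoate
Conditions: 15, LiN(i-Pr)2 (2 equiv), THF, −78 °C; then 14, −78 → 0 °C; aq. NH4Cl
Reagents that add atoms: none
Why: Crossed Claisen condensation in which the lithium enolate of methyl acetate acylates the non-enolisable α,α-dimethoxy ester to give the β-keto ester.

**Step 9**
Reactants: 13 2-[(1R,2R)-2-(TBSO-methyl)-3,3-dimethyl-1-(TMSO)cyclopentyl]prop-2-en-1-ol; 16 methyl 4,4-dimethoxy-3-oxopentanoate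
Product: 17 2-[(1R,2R)-2-(TBSO-methyl)-3,3-dimethyl-1-(TMSO)cyclopentyl]prop-2-en-1-yl 4,4-dimethoxy-3-oxopentanoate
Conditions: DMAP (0.3 equiv), toluene, 110 °C, 4 Å molecular sieves
Reagents that add atoms: none
Why: DMAP-catalysed transesterification of a β-keto ester (through the acylketene) acylates the only free, primary allylic hydroxyl, the tertiary silyl ether being inert.

**Step 10**
Reactants: 17 2-[(1R,2R)-2-(TBSO-methyl)-3,3-dimethyl-1-(TMSO)cyclopentyl]prop-2-en-1-yl 4,4-dimethoxy-3-oxopentanoate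
Product: 18 2-[(1R,2R)-2-(TBSO-methyl)-3,3-dimethyl-1-(TMSO)cyclopentyl]prop-2-en-1-yl 2-diazo-4,4-dimethoxy-3-oxopentanoate
Conditions: 4-acetamidobenzenesulfonyl azide, Et3N, MeCN, 0 °C → rt
Reagents that add atoms: 4-acetamidobenzenesulfonyl azide, CC(=O)Nc1ccc(cc1)S(=O)(=O)N=[N+]=[N-]
Why: Regitz diazo transfer to the activated methylene of the 1,3-dicarbonyl unit.

**Step 11**
Reactants: 18 2-[(1R,2R)-2-(TBSO-methyl)-3,3-dimethyl-1-(TMSO)cyclopentyl]prop-2-en-1-yl 2-diazo-4,4-dimethoxy-3-oxopentanoate
Product: 20 (6S,11S)-11-(TBSO-methyl)-4-(2,2-dimethoxypropanoyl)-10,10-dimethyl-2-oxaspiro[5.5]undecane-3,7-dione (C-4 epimers), via cyclopropane-fused lactone 19 (not isolated)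
Conditions: Rh2(OAc)4 (2 mol %), CH2Cl2, 40 °C, slow addition of 18; then Sc(OTf)3 (10 mol %), 0 °C → rt; aq. NaHCO3
Reagents that add atoms: none
Why: Proposed new method: Rh2(OAc)4 converts 18 into an electrophilic carbenoid that adds to the tethered 1,1-disubstituted alkene, closing the γ-lactone and the cyclopropane in one intramolecular [2+1] event (known for allyl α-diazo-β-keto esters), and Sc(OTf)3 then chelates the 1,3-dicarbonyl unit of the donor–acceptor cyclopropane 19 and heterolyses its C8–C10 bond while C-5 shifts from the silyloxy carbon C-1 to C-10 (semipinacol 1,2-shift), the silyl group being lost from the oxocarbenium ion. The closest known reaction types are the Lewis-acid opening of cyclopropane-1,1-dicarbonyl compounds to 1,3-zwitterions and the semipinacol ring expansion of 2,3-epoxy silyl ethers of 1-alkenylcycloalkanols, here merged so that a C–C bond instead of a C–O bond is the leaving bond. Ring A arises from the cyclopentane by one-carbon ring expansion through the 1,2-shift, and the δ-lactone arises from the γ-lactone by cleavage of the fused cyclopropane bond, so both six-membered rings form by ring enlargement driven by release of cyclopropane strain and by C=O formation. Spiro C-10 is set in the cyclopropanation, where the carbenoid should attack the alkene face anti to the C1–C5 bond with the C1–OSiMe3 bond in the inside position (the outside position is crowded by the CH2O arm), and it is then transferred stereospecifically because C-5 enters anti to the departing C-8 with retention at C-5. The step needs migration of C-5 in preference to C-2, which the higher substitution of C-5 and its antiperiplanar placement in the reactive rotamer should secure, and it needs the shift to outrun closure of the zwitterion by the ketone oxygen or proton loss, which the silyl-ether push and the irreversible formation of the C-1 ketone should secure; C-8 of 20 is epimerisable and is levelled in step 12.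

**Step 12**
Reactants: 20 (6S,11S)-11-(TBSO-methyl)-4-(2,2-dimethoxypropanoyl)-10,10-dimethyl-2-oxaspiro[5.5]undecane-3,7-dione
Product: 22 (6S,11S)-11-(TBSO-methyl)-4-(2,2-dimethoxypropanoyl)-10,10-dimethyl-2-oxaspiro[5.5]undec-4-ene-3,7-dione, via selenide 21 (not isolated)
Conditions: PhSeCl, pyridine, CH2Cl2, 0 °C; then 30% aq. H2O2, 0 °C → rt
Reagents that add atoms: none
Why: α-Selenenylation of the enolised β-keto lactone followed by oxidation and selenoxide syn-elimination should introduce the C8=C9 double bond selectively, because pyridine does not enolise the ring A ketone, and it removes the undefined C-8 centre.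

**Step 13**
Reactants: 22 (6S,11S)-11-(TBSO-methyl)-4-(2,2-dimethoxypropanoyl)-10,10-dimethyl-2-oxaspiro[5.5]undec-4-ene-3,7-dione; 23 buta-1,3-diene
Product: 24 (1S,6S,4a'S,8a'S)-6-(TBSO-methyl)-8a'-(2,2-dimethoxypropanoyl)-5,5-dimethyl-4a',5',8',8a'-tetrahydrospiro[cyclohexane-1,4'-isochromene]-1',2(3'H)-dione
Conditions: 23 (excess), ZnCl2 (30 mol %), CH2Cl2, sealed tube, 0 °C → rt
Reagents that add atoms: none
Why: Lewis-acid-catalysed Diels–Alder reaction of the doubly activated alkene, in which suprafacial addition gives the cis lactone/cyclohexene fusion and sets C-8 and C-9 together, and the diene should add to the lactone face flanked by the flat C-1 carbonyl, anti to the bulkier C-5 (CH2OTBS, gem-dimethyl) side of spiro C-10.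

**Step 14**
Reactants: 24 (1S,6S,4a'S,8a'S)-6-(TBSO-methyl)-8a'-(2,2-dimethoxypropanoyl)-5,5-dimethyl-4a',5',8',8a'-tetrahydrospiro[cyclohexane-1,4'-isochromene]-1',2(3'H)-dione
Product: 25 (1S,6S,4a'S,8a'S)-6-(TBSO-methyl)-8a'-(2,2-dimethoxypropanoyl)-5,5-dimethyl-4a',5',8',8a'-tetrahydrospiro[cyclohex-3-ene-1,4'-isochromene]-1',2(3'H)-dione
Conditions: IBX, DMSO, 70 °C
Reagents that add atoms: none
Why: IBX-mediated dehydrogenation of a ketone to the enone, in which only C-2 of the C-1 ketone carries enolisable hydrogen, since C-10 and C-8 are quaternary.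

**Step 15**
Reactants: 25 (1S,6S,4a'S,8a'S)-6-(TBSO-methyl)-8a'-(2,2-dimethoxypropanoyl)-5,5-dimethyl-4a',5',8',8a'-tetrahydrospiro[cyclohex-3-ene-1,4'-isochromene]-1',2(3'H)-dione
Product: 26 ether-bridged diketone (8,8-dimethyl-6-oxabicyclo[3.2.1]octan-3-one spiro-linked through its C-2 to C-4 of the cis-fused 8a-pyruvoyl-4a,5,8,8a-tetrahydroisochroman-1-one)
Conditions: TFA–H2O (9:1), CH2Cl2, 0 °C → rt
Reagents that add atoms: water, O
Why: Aqueous acid removes the silyl ether and hydrolyses the dimethyl ketal, and the liberated C6–OH adds to the enone in an acid-catalysed intramolecular oxa-Michael reaction whose tether can reach only one face of C-3, which fixes that stereocentre.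

**Step 16**
Reactants: 26 ether-bridged diketone
Product: 27 11,12-didehydro precursor of the target (bicyclo[3.2.1]oct-2-ene with the C-15 ketone and the C-16 tertiary alcohol in place)
Conditions: Sc(OTf)3 (10 mol %), CH2Cl2, rt
Reagents that add atoms: none
Why: Lewis-acid-catalysed intramolecular carbonyl-ene reaction of the chelated 1,2-diketone, in which the axial pyruvoyl carbonyl carbon reaches the nearer alkene carbon C-13 (five-membered ring D) on the only accessible face, which fixes C-13, while the cyclic six-centre transition state requires the carbonyl oxygen to take the pseudoaxial allylic hydrogen from C-11, which places the new hydroxyl endo (towards C-11) and the methyl exo at C-16.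

**Step 17**
Reactants: 27 11,12-didehydro precursor of the target
Product: 28 CNP0538153.1 (target)
Conditions: H2 (1 atm), 10% Pd/C, EtOAc, rt
Reagents that add atoms: none
Why: Heterogeneous catalytic hydrogenation of the isolated cis-disubstituted alkene, in which ketones, lactone and the tertiary alcohol are inert and no stereocentre is formed.

**Compound list**
1 | 3,3-dimethylpent-4-enoic acid | C=CC(C)(C)CC(=O)O | starting material
2 | (S)-4-benzyloxazolidin-2-one | O=C1N[C@@H](Cc2ccccc2)CO1 | starting material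
3 | 3,3-dimethylpent-4-enoic pivalic anhydride | C=CC(C)(C)CC(=O)OC(=O)C(C)(C)C | intermediate
4 | (S)-4-benzyl-3-(3,3-dimethylpent-4-enoyl)oxazolidin-2-one | C=CC(C)(C)CC(=O)N1[C@@H](Cc2ccccc2)COC1=O | intermediate
5 | (S)-4-benzyl-3-[(R)-2-(hydroxymethyl)-3,3-dimethylpent-4-enoyl]oxazolidin-2-one | C=CC(C)(C)[C@H](CO)C(=O)N1[C@@H](Cc2ccccc2)COC1=O | intermediate
6 | (S)-4-benzyl-3-[(R)-2-(TBSO-methyl)-3,3-dimethylpent-4-enoyl]oxazolidin-2-one | C=CC(C)(C)[C@H](CO[Si](C)(C)C(C)(C)C)C(=O)N1[C@@H](Cc2ccccc2)COC1=O | intermediate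
7 | (S)-2-(TBSO-methyl)-3,3-dimethylpent-4-en-1-ol | C=CC(C)(C)[C@H](CO[Si](C)(C)C(C)(C)C)CO | intermediate
8 | (R)-2-(TBSO-methyl)-3,3-dimethylpent-4-enal | C=CC(C)(C)[C@H](CO[Si](C)(C)C(C)(C)C)C=O | intermediate
9 | (R)-2-(TBSO-methyl)-3,3-dimethylcyclopentan-1-one | O=C1CCC(C)(C)[C@@H]1CO[Si](C)(C)C(C)(C)C | intermediate
10 | 2-bromoprop-2-en-1-ol | C=C(Br)CO | starting material
11 | (1R,2R)-2-(TBSO-methyl)-1-(3-hydroxyprop-1-en-2-yl)-3,3-dimethylcyclopentan-1-ol (formed as its dialkoxide) | CC1(C)CC[C@](O)(C(=C)CO)[C@H]1CO[Si](C)(C)C(C)(C)C | intermediate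
12 | bis(trimethylsilyl) ether of 11 | CC1(C)CC[C@](O[Si](C)(C)C)(C(=C)CO[Si](C)(C)C)[C@H]1CO[Si](C)(C)C(C)(C)C | intermediate
13 | 2-[(1R,2R)-2-(TBSO-methyl)-3,3-dimethyl-1-(TMSO)cyclopentyl]prop-2-en-1-ol | CC1(C)CC[C@](O[Si](C)(C)C)(C(=C)CO)[C@H]1CO[Si](C)(C)C(C)(C)C | intermediate
14 | methyl 2,2-dimethoxypropanoate | COC(=O)C(C)(OC)OC | starting material
15 | methyl acetate | CC(=O)OC | starting material
16 | methyl 4,4-dimethoxy-3-oxopentanoate | COC(=O)CC(=O)C(C)(OC)OC | intermediate
17 | 2-[(1R,2R)-2-(TBSO-methyl)-3,3-dimethyl-1-(TMSO)cyclopentyl]prop-2-en-1-yl 4,4-dimethoxy-3-oxopentanoate | CC1(C)CC[C@](O[Si](C)(C)C)(C(=C)COC(=O)CC(=O)C(C)(OC)OC)[C@H]1CO[Si](C)(C)C(C)(C)C | intermediate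
18 | 2-[(1R,2R)-2-(TBSO-methyl)-3,3-dimethyl-1-(TMSO)cyclopentyl]prop-2-en-1-yl 2-diazo-4,4-dimethoxy-3-oxopentanoate | CC1(C)CC[C@](O[Si](C)(C)C)(C(=C)COC(=O)C(=[N+]=[N-])C(=O)C(C)(OC)OC)[C@H]1CO[Si](C)(C)C(C)(C)C | intermediate
19 | (1R,5R)-5-[(1R,2R)-2-(TBSO-methyl)-3,3-dimethyl-1-(TMSO)cyclopentyl]-1-(2,2-dimethoxypropanoyl)-3-oxabicyclo[3.1.0]hexan-2-one | O=C1OC[C@]2(C[C@@]12C(=O)C(C)(OC)OC)[C@@]3(O[Si](C)(C)C)CCC(C)(C)[C@@H]3CO[Si](C)(C)C(C)(C)C | intermediate
20 | (6S,11S)-11-(TBSO-methyl)-4-(2,2-dimethoxypropanoyl)-10,10-dimethyl-2-oxaspiro[5.5]undecane-3,7-dione (C-4 epimers) | CC1(C)CCC(=O)[C@]2(COC(=O)C(C2)C(=O)C(C)(OC)OC)[C@H]1CO[Si](C)(C)C(C)(C)C | intermediate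
21 | 4-(phenylselanyl) derivative of 20 | CC1(C)CCC(=O)[C@]2(COC(=O)C(C2)([Se]c3ccccc3)C(=O)C(C)(OC)OC)[C@H]1CO[Si](C)(C)C(C)(C)C | intermediate
22 | (6S,11S)-11-(TBSO-methyl)-4-(2,2-dimethoxypropanoyl)-10,10-dimethyl-2-oxaspiro[5.5]undec-4-ene-3,7-dione | CC1(C)CCC(=O)[C@]2(COC(=O)C(=C2)C(=O)C(C)(OC)OC)[C@H]1CO[Si](C)(C)C(C)(C)C | intermediate
23 | buta-1,3-diene | C=CC=C | starting material
24 | (1S,6S,4a'S,8a'S)-6-(TBSO-methyl)-8a'-(2,2-dimethoxypropanoyl)-5,5-dimethyl-4a',5',8',8a'-tetrahydrospiro[cyclohexane-1,4'-isochromene]-1',2(3'H)-dione | CC1(C)CCC(=O)[C@]2(COC(=O)[C@]3(CC=CC[C@H]32)C(=O)C(C)(OC)OC)[C@H]1CO[Si](C)(C)C(C)(C)C | intermediate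
25 | (1S,6S,4a'S,8a'S)-6-(TBSO-methyl)-8a'-(2,2-dimethoxypropanoyl)-5,5-dimethyl-4a',5',8',8a'-tetrahydrospiro[cyclohex-3-ene-1,4'-isochromene]-1',2(3'H)-dione | CC1(C)C=CC(=O)[C@]2(COC(=O)[C@]3(CC=CC[C@H]32)C(=O)C(C)(OC)OC)[C@H]1CO[Si](C)(C)C(C)(C)C | intermediate
26 | ether-bridged diketone (6-oxabicyclo[3.2.1]octan-3-one spiro-linked to the cis-fused 8a-pyruvoyl-tetrahydroisochroman-1-one) | CC1(C)[C@@H]2CC(=O)[C@]3(COC(=O)[C@]4(CC=CC[C@H]43)C(=O)C(C)=O)[C@H]1CO2 | intermediate
27 | 11,12-didehydro precursor of the target | CC1(C)[C@@H]2CC(=O)[C@]3(COC(=O)[C@@]45C[C@@H](C=C[C@H]43)[C@@](C)(O)C5=O)[C@H]1CO2 | intermediate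
28 | CNP0538153.1 (C-3 S, C-5 S, C-8 S, C-9 S, C-10 S, C-13 R, C-16 R) | CC1(C)[C@@H]2CC(=O)[C@]3(COC(=O)[C@@]45C[C@@H](CC[C@H]43)[C@@](C)(O)C5=O)[C@H]1CO2 | target

**Totals and risks**
Total step count: 17. Longest linear sequence: 16 steps (steps 1 to 7 and 9 to 17).

Steps most likely to fail:

1. Step 11 (proposed new method). The cyclopropane may resist ionisation under a mild Lewis acid. The zwitterion may instead close through the ketone oxygen or lose a proton. C-2 may migrate in place of C-5. The facial selectivity of the cyclopropanation, which fixes C-10, may be poor. A bypass by known chemistry sets out from 17. Epoxidation of the 1,1-disubstituted alkene (mCPBA, NaHCO3, CH2Cl2, 0 °C) should give the epoxy silyl ether F1. Its semipinacol rearrangement (TMSOTf cat., CH2Cl2, −78 °C), the established ring expansion of epoxides of 1-alkenylcycloalkanol silyl ethers, should give the ring-expanded hydroxymethyl ketone F2 with the same sense at C-10. Dess–Martin oxidation should give the aldehyde F3. Intramolecular Knoevenagel condensation of the β-keto ester arm onto the aldehyde (piperidinium acetate, benzene, rt) should close the δ-lactone and come back to the route at 22, replacing steps 10 to 12.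

2. Step 13. Cycloaddition at the neopentyl C-9 may be sluggish, the diene may polymerise, and the facial selectivity at the spiro centre may be poor. The fallback sets out from 22. A thermal Diels–Alder reaction with the far more reactive 2-(trimethylsilyloxy)buta-1,3-diene (toluene, 60 °C) should give the silyl enol ether F4 with the oxygen at C-12. CsF and PhNTf2 (DME, rt) should convert it into the enol triflate F5. Palladium-catalysed formate reduction (Pd(OAc)2, PPh3, HCO2H, Bu3N, DMF, 60 °C) should remove the triflate and come back to the route at 24.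

3. Step 16. Closure may occur at C-12 with hydrogen transfer from C-14 (bicyclo[2.2.2]octene formation), or Prins-type side reactions may intervene. The fallback sets out from 22 and builds an electronic bias into the alkene. A Diels–Alder reaction with 2-chlorobuta-1,3-diene (ZnCl2, CH2Cl2) should give the chloro adduct F6 with chlorine at C-12. IBX dehydrogenation should give the chloro enone F7, and TFA–H2O should give the chloro diketone F8. In the Lewis-acid ene closure the chlorine should stabilise positive charge at C-12 and direct bond formation to C-13, giving the vinyl chloride F9. Hydrogenation with hydrogenolysis of the vinyl chloride (H2, Pd/C, Et3N, EtOAc) should come back to the route at 28.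

**Further compounds**
F1 | step 11 | epoxide of 17 ({2-[(1R,2R)-2-(TBSO-methyl)-3,3-dimethyl-1-(TMSO)cyclopentyl]oxiran-2-yl}methyl 4,4-dimethoxy-3-oxopentanoate) | CC1(C)CC[C@](O[Si](C)(C)C)([C@]2(COC(=O)CC(=O)C(C)(OC)OC)CO2)[C@H]1CO[Si](C)(C)C(C)(C)C
F2 | step 11 | [(1R,2S)-2-(TBSO-methyl)-1-(hydroxymethyl)-3,3-dimethyl-6-oxocyclohexyl]methyl 4,4-dimethoxy-3-oxopentanoate | CC1(C)CCC(=O)[C@](CO)(COC(=O)CC(=O)C(C)(OC)OC)[C@H]1CO[Si](C)(C)C(C)(C)C
F3 | step 11 | [(1S,2S)-2-(TBSO-methyl)-1-formyl-3,3-dimethyl-6-oxocyclohexyl]methyl 4,4-dimethoxy-3-oxopentanoate | CC1(C)CCC(=O)[C@](C=O)(COC(=O)CC(=O)C(C)(OC)OC)[C@H]1CO[Si](C)(C)C(C)(C)C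
F4 | step 13 | 6'-(trimethylsilyloxy) derivative of 24 (silyl enol ether at C-12) | CC1(C)CCC(=O)[C@]2(COC(=O)[C@]3(CC=C(O[Si](C)(C)C)C[C@H]32)C(=O)C(C)(OC)OC)[C@H]1CO[Si](C)(C)C(C)(C)C
F5 | step 13 | 6'-(trifluoromethanesulfonyloxy) derivative of 24 (enol triflate at C-12) | CC1(C)CCC(=O)[C@]2(COC(=O)[C@]3(CC=C(OS(=O)(=O)C(F)(F)F)C[C@H]32)C(=O)C(C)(OC)OC)[C@H]1CO[Si](C)(C)C(C)(C)C
F6 | step 16 | 6'-chloro derivative of 24 (chlorine at C-12) | CC1(C)CCC(=O)[C@]2(COC(=O)[C@]3(CC=C(Cl)C[C@H]32)C(=O)C(C)(OC)OC)[C@H]1CO[Si](C)(C)C(C)(C)C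
F7 | step 16 | 6'-chloro derivative of 25 | CC1(C)C=CC(=O)[C@]2(COC(=O)[C@]3(CC=C(Cl)C[C@H]32)C(=O)C(C)(OC)OC)[C@H]1CO[Si](C)(C)C(C)(C)C
F8 | step 16 | 12-chloro derivative of 26 | CC1(C)[C@@H]2CC(=O)[C@]3(COC(=O)[C@]4(CC=C(Cl)C[C@H]43)C(=O)C(C)=O)[C@H]1CO2
F9 | step 16 | 12-chloro derivative of 27 | CC1(C)[C@@H]2CC(=O)[C@]3(COC(=O)[C@@]45C[C@@H](C(Cl)=C[C@H]43)[C@@](C)(O)C5=O)[C@H]1CO2
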